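**Analysis of the target**

Compound 14 is a 2-aryl-3-(hydroxymethyl)-2,3-dihydrobenzofuran. In benzofuran numbering, ring A (the benzo ring) carries a methoxy group at C7 and a methyl propanoate chain at C5. C2 carries ring B, a 4-hydroxy-3,5-dimethoxyphenyl group, and C3 carries the hydroxymethyl carbon C9. There are two adjacent stereocentres, C2 (S) and C3 (R), with the aryl group and C9 trans across the five-membered ring. The sensitive element is the para-hydroxybenzyl aryl ether at C2: once the ring B phenol is free, acid or strong base can ionise C2–O1 through a quinone methide and epimerise or open the ring. A methyl ester and a primary alcohol must coexist at the end, so late hydride reduction or saponification is excluded. C3 has no acidifying group, so the trans relationship cannot be corrected by epimerisation and must be delivered directly, together with the absolute configuration. The strategy rests on one feature: C7a and C3a are neighbouring carbons of ring A, bound to O1 and to C3, and O1–C2–C3 is the opened form of the cis-epoxide of a Z-cinnamyl ether. The C7 methoxy group sits ortho to C7a, exactly where ortho C–H functionalisation of an aryl halide needs a blocking substituent.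

**Retrosynthetic reasoning**

14 to 13 to 12 (protecting groups). The ring B phenol is masked as a tosyl ester and C9–OH as a silyl ether. The sulfonate makes ring B electron-poor, which the key step needs, and it prevents quinone methide chemistry until the end. The silyl ether is removed first and the sulfonate last, so that the free phenol never meets fluoride or acid.

12 to 4 + 11 (key disconnection, C3–C3a and O1–C7a). Both bonds leave adjacent carbons of ring A. Cutting them reduces ring A to the simple aryl iodide 4, with no phenol, and puts both stereocentres into epoxide 11. The forward reaction is a Catellani-type ortho alkylation and ipso etherification, with palladium and a strained bicyclic alkene as transient mediator. It must open 11 at C3 with inversion, leave the C2–O bond intact, and close the ring at the carbon that carried iodine.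

11 to 10 (the two stereocentres). Because C3 is inverted once and C2 is retained, the trans ring requires a cis-epoxide. This is reached by catalytic asymmetric epoxidation of Z-alkene 10, so one step sets both centres.

10 to 9 to 6 + 8 (Z-alkene). The Z geometry comes from syn semi-hydrogenation of alkyne 9. The aryl–alkynyl bond is cut to bromide 6 and silyl propargyl ether 8, joined by Sonogashira coupling. Compound 6 is the sulfonate of phenol 5, and 8 is the silyl ether of alcohol 7.

4 to 3 to 2 to 1 (ring A). The C–I bond is introduced last by halogen exchange on bromide 3, so the labile iodide is not carried through a hydrogenation. Compound 3 comes from chemoselective reduction of cinnamate 2, and 2 from Wittig olefination of aldehyde 1.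

**Alternatives that were turned down**

Alternative 1: The ring is cut at C3–C3a and C9 is stripped of its oxygen. This leads back to the ring A iodide A1, an aryl ether of a 1-(ring B)allyl alcohol that already carries C2.
- Forward key step: a tin hydride chain generates the aryl radical at C3a, which closes 5-exo onto the vinyl group. The primary C9 radical is captured by a persistent nitroxyl to give alkoxyamine A2. The N–O bond and the benzyl ether are cleaved later.
- For it: such closures are fast and tolerate esters. The tether fixes the site of C–C bond formation, so there is no regiochemical question, and on this point it is stronger than the chosen route. C2 is secured beforehand.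
- Against it: C3 is formed under substrate control alone through an early transition state, so poor diastereocontrol must be expected and cannot be repaired, since C3 has no acidifying group. Oxygen capture competes with hydrogen transfer to the C9 radical and with trapping of the aryl radical before cyclisation. A1 needs an enantioselective etherification of a doubly ortho-substituted iodophenol. Two extra unmasking steps and stoichiometric tin follow.
- Comparison: the chosen route gives up regiochemical certainty but transfers both centres stereospecifically from one catalytic asymmetric step.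

Alternative 2: Cutting C2–C3 leads to aryldiazoacetate A3. The future C3 is a carbenoid carbon on ring A and the future C2 is the methylene of a ring B benzyl ether on the ortho oxygen.
- Forward key step: a chiral dirhodium tetracarboxylate expels N2 and the carbenoid inserts into the ArO–CH2–aryl C–H bond, closing the ring as ester A4.
- For it: this is the best-precedented asymmetric entry to trans-2-aryl-2,3-dihydrobenzofuran-3-carboxylates. The catalyst sets the configuration, the ester allows epimerisation to trans, and the regiochemistry is certain. In reliability of the key step it is clearly ahead of the chosen route.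
- Against it: C3 arrives as an ester that must be reduced to C9H2OH, which is incompatible with the side-chain methyl ester. Ring A therefore needs a C5 bromide, and the chain is appended afterwards by Heck coupling and hydrogenation. This makes a long linear sequence through a diazo compound. Basic epimerisation can also open the ring by elimination of the phenoxide and erase C2.
- Comparison: the chosen route is convergent and shorter and brings the chain and the correct oxidation level at C9 from the start. An adapted form of this alternative is kept as the reserve for the key step.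

Alternative 3: C2 is excised as a one-carbon unit by cutting O1–C2 and C2–C3. This gives ring A phenol A5, with a sulfonyl group on the carbon that becomes C3, and the ring B benzylsulfonium salt A6 of a chiral sulfide, which is used as the enantiomer required to deliver the (2S,3R) ring.
- Forward key step: carbonate base eliminates sulfinate from A5 to give ortho-quinone methide A7 and deprotonates A6. The ylide carbon adds to the methide carbon (C2–C3) and the phenoxide displaces the sulfide (O1–C2), giving A8.
- For it: the bond polarities are the natural ones, so regiochemistry is certain. The conditions are mild and metal-free, the anti betaine closes to the trans ring, and A8 is only a protecting-group variant of 12.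
- Against it: the absolute configuration depends on a stoichiometric chiral sulfide transferring a semi-stabilised benzyl ylide, for which betaine formation is partly reversible and facial control is less dependable. A7 can tautomerise to the ortho-hydroxystyrene before it is trapped. A5 needs several steps of ortho-functionalisation of a phenol.
- Comparison: the chosen route is weaker in regiochemical certainty but sets the stereocentres by a mature catalytic epoxidation followed by stereospecific transfer.

Key step: step 9

Assumption: the (R,R)-configured manganese salen catalyst is taken to give the (2R,3S)-oxirane, by analogy with its facial preference for Z-1-arylalkenes and cyclic analogues; if the sense is opposite on this substrate, the enantiomeric catalyst is used with no other change.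

**Route**

Step 1
Reactants: 1 4-bromo-3-methoxybenzaldehyde
Product: 2 methyl (E)-3-(4-bromo-3-methoxyphenyl)prop-2-enoate
Conditions: Ph3P=CHCO2Me (1.1 equiv), toluene, 80 °C
Reagents that add atoms: methyl (triphenylphosphoranylidene)acetate, COC(=O)C=P(c1ccccc1)(c1ccccc1)c1ccccc1
Why: Wittig olefination with a stabilised ylide should give the E-cinnamate; the geometry is irrelevant because the double bond is reduced next.

Step 2
Reactants: 2 methyl (E)-3-(4-bromo-3-methoxyphenyl)prop-2-enoate
Product: 3 methyl 3-(4-bromo-3-methoxyphenyl)propanoate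
Conditions: H2 (3 atm), RhCl(PPh3)3 (3 mol %), THF/MeOH (1:1), 40 °C
Reagents that add atoms: none
Why: Homogeneous rhodium-catalysed hydrogenation should saturate the conjugated C=C without touching the aryl C–Br bond, which heterogeneous palladium would cleave.

Step 3
Reactants: 3 methyl 3-(4-bromo-3-methoxyphenyl)propanoate
Product: 4 methyl 3-(4-iodo-3-methoxyphenyl)propanoate
Conditions: CuI (10 mol %), trans-N,N'-dimethylcyclohexane-1,2-diamine (20 mol %), NaI (2 equiv), 1,4-dioxane, 110 °C
Reagents that add atoms: sodium iodide, [Na+].[I-]
Why: Copper-catalysed aromatic Finkelstein exchange, driven by precipitation of NaBr from dioxane; the ester and the ortho methoxy group are tolerated.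

Step 4
Reactants: 5 4-bromo-2,6-dimethoxyphenol
Product: 6 4-bromo-2,6-dimethoxyphenyl 4-methylbenzenesulfonate
Conditions: TsCl (1.2 equiv), Et3N (2 equiv), DMAP (5 mol %), CH2Cl2, 0 °C to rt
Reagents that add atoms: 4-methylbenzenesulfonyl chloride, Cc1ccc(cc1)S(=O)(=O)Cl
Why: O-Sulfonylation of the phenol; the tosylate is an electron-withdrawing mask that should survive coupling, hydrogenation, hypochlorite and the key step.

Step 5
Reactants: 7 prop-2-yn-1-ol
Product: 8 tert-butyldimethyl(prop-2-yn-1-yloxy)silane
Conditions: TBSCl (1.05 equiv), imidazole (1.5 equiv), CH2Cl2, 0 °C to rt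
Reagents that add atoms: tert-butyldimethylsilyl chloride, CC(C)(C)[Si](C)(C)Cl
Why: Standard silylation of a primary alcohol; the silyl ether is the least electron-withdrawing oxygen protecting group for the later opening at C3.

Step 6
Reactants: 6 4-bromo-2,6-dimethoxyphenyl 4-methylbenzenesulfonate; 8 tert-butyldimethyl(prop-2-yn-1-yloxy)silane
Product: 9 4-[3-(tert-butyldimethylsilyloxy)prop-1-yn-1-yl]-2,6-dimethoxyphenyl 4-methylbenzenesulfonate
Conditions: PdCl2(PPh3)2 (3 mol %), CuI (5 mol %), Et3N/DMF (1:2), 70 °C
Reagents that add atoms: none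
Why: Sonogashira coupling at the unhindered C–Br bond; the aryl sulfonate, flanked by two methoxy groups, should be inert to zerovalent palladium carrying triphenylphosphine.

Step 7
Reactants: 9 4-[3-(tert-butyldimethylsilyloxy)prop-1-yn-1-yl]-2,6-dimethoxyphenyl 4-methylbenzenesulfonate
Product: 10 4-[(1Z)-3-(tert-butyldimethylsilyloxy)prop-1-en-1-yl]-2,6-dimethoxyphenyl 4-methylbenzenesulfonate
Conditions: H2 (1 atm), Pd/CaCO3 poisoned with Pb(OAc)2, quinoline, EtOAc, rt
Reagents that add atoms: none
Why: Lindlar semi-hydrogenation; syn delivery of hydrogen on the poisoned surface should give the Z-alkene and stop there.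

Step 8
Reactants: 10 4-[(1Z)-3-(tert-butyldimethylsilyloxy)prop-1-en-1-yl]-2,6-dimethoxyphenyl 4-methylbenzenesulfonate
Product: 11 4-[(2R,3S)-3-(tert-butyldimethylsilyloxymethyl)oxiran-2-yl]-2,6-dimethoxyphenyl 4-methylbenzenesulfonate (cis)
Conditions: (R,R)-(salen)MnCl [salen = N,N'-bis(3,5-di-tert-butylsalicylidene)cyclohexane-1,2-diamine dianion] (5 mol %), 4-phenylpyridine N-oxide (20 mol %), aq NaOCl (pH 11.3), CH2Cl2, 0 °C
Reagents that add atoms: sodium hypochlorite, [Na+].[O-]Cl
Why: Jacobsen–Katsuki epoxidation; Z-1-aryl alkenes are the class on which the chiral oxo species of pentavalent manganese discriminates faces best, so the catalyst alone sets both oxirane centres in one event. Low temperature and the N-oxide ligand favour fast collapse of the radical intermediate, which should preserve the cis geometry.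

Step 9
Reactants: 4 methyl 3-(4-iodo-3-methoxyphenyl)propanoate; 11 4-[(2R,3S)-3-(tert-butyldimethylsilyloxymethyl)oxiran-2-yl]-2,6-dimethoxyphenyl 4-methylbenzenesulfonate
Product: 12 methyl 3-[(2S,3R)-3-(tert-butyldimethylsilyloxymethyl)-2-[3,5-dimethoxy-4-(4-methylbenzenesulfonyloxy)phenyl]-7-methoxy-2,3-dihydro-1-benzofuran-5-yl]propanoate
Conditions: 4 (1.5 equiv), 11 (1.0 equiv), Pd(OAc)2 (10 mol %), RuPhos (20 mol %), norbornene (0.5 equiv), K2CO3 (2.5 equiv), DMF, 90 °C
Reagents that add atoms: none
Why: Proposed new method: zerovalent palladium inserts into the C–I bond of 4, norbornene inserts, and carbonate-assisted C–H palladation at the only free ortho position gives the five-membered aryl–norbornyl palladacycle of divalent palladium; this electron-rich centre is expected to open 11 by backside attack at C3, the resulting alkyl(alkoxo) complex of tetravalent palladium forms C3–C3a by reductive elimination, norbornene is expelled by beta-carbon elimination because the arene is now flanked by the C7 methoxy group and the new alkyl group, and the remaining aryl(alkoxo)palladium species forms O1–C7a. The closest known reaction type is the palladium/norbornene annulation of ortho-substituted aryl iodides with terminal epoxides to 2-substituted 2,3-dihydrobenzofurans, where the metal attacks a primary carbon; attack at a secondary carbon of an internal aryl epoxide is without precedent. The dihydrofuran ring closes by C–O reductive elimination from a six-membered oxapalladacycle (Pd, C7a, C3a, C3, C2, O1), a formal [3+2] annulation across the C7a–C3a edge of ring A. No stereocentre is made from a prochiral centre: C3 is inverted once in the SN2 opening and C2 keeps its C–O bond, so the cis-(2R,3S) oxirane maps onto the trans-(2S,3R) ring and the configuration is controlled entirely by step 8. The step needs attack at C3 and not at the benzylic C2; the tosyloxy and the two meta methoxy groups make ring B electron-poor and remove the cation-like stabilisation that normally draws nucleophiles to a benzylic epoxide carbon, and no Lewis acid or halide additive is present that would promote benzylic ionisation. It also needs a single ortho functionalisation, secured by the C7 methoxy group of 4, and selectivity for C–I over the aryl sulfonate, secured by the two methoxy groups flanking the sulfonate and by the much higher reactivity of the iodide.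

Step 10
Reactants: 12 methyl 3-[(2S,3R)-3-(tert-butyldimethylsilyloxymethyl)-2-[3,5-dimethoxy-4-(4-methylbenzenesulfonyloxy)phenyl]-7-methoxy-2,3-dihydro-1-benzofuran-5-yl]propanoate
Product: 13 methyl 3-[(2S,3R)-2-[3,5-dimethoxy-4-(4-methylbenzenesulfonyloxy)phenyl]-3-(hydroxymethyl)-7-methoxy-2,3-dihydro-1-benzofuran-5-yl]propanoate
Conditions: HF·pyridine, pyridine/THF, 0 °C to rt
Reagents that add atoms: none
Why: Fluoride cleavage of the primary silyl ether; buffered HF should leave the methyl ester, the aryl sulfonate and the benzylic ether untouched, and with the phenol still sulfonylated no quinone methide can form.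

Step 11
Reactants: 13 methyl 3-[(2S,3R)-2-[3,5-dimethoxy-4-(4-methylbenzenesulfonyloxy)phenyl]-3-(hydroxymethyl)-7-methoxy-2,3-dihydro-1-benzofuran-5-yl]propanoate
Product: 14 methyl 3-[(2S,3R)-2-(4-hydroxy-3,5-dimethoxyphenyl)-3-(hydroxymethyl)-7-methoxy-2,3-dihydro-1-benzofuran-5-yl]propanoate
Conditions: Mg turnings (10 equiv), MeOH, rt; aq NH4Cl
Reagents that add atoms: none
Why: Single-electron reduction by magnesium in methanol cleaves the S–O bond of the aryl sulfonate to phenoxide and sulfinate; methanol as solvent makes any transesterification of the methyl ester degenerate, and the stereocentres are not involved.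

**Compound list**

1 | 4-bromo-3-methoxybenzaldehyde | COc1cc(C=O)ccc1Br | starting material
2 | methyl (E)-3-(4-bromo-3-methoxyphenyl)prop-2-enoate | COC(=O)/C=C/c1ccc(Br)c(OC)c1 | intermediate
3 | methyl 3-(4-bromo-3-methoxyphenyl)propanoate | COC(=O)CCc1ccc(Br)c(OC)c1 | intermediate
4 | methyl 3-(4-iodo-3-methoxyphenyl)propanoate | COC(=O)CCc1ccc(I)c(OC)c1 | intermediate
5 | 4-bromo-2,6-dimethoxyphenol | COc1cc(Br)cc(OC)c1O | starting material
6 | 4-bromo-2,6-dimethoxyphenyl 4-methylbenzenesulfonate | COc1cc(Br)cc(OC)c1OS(=O)(=O)c1ccc(C)cc1 | intermediate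
7 | prop-2-yn-1-ol | C#CCO | starting material
8 | tert-butyldimethyl(prop-2-yn-1-yloxy)silane | C#CCO[Si](C)(C)C(C)(C)C | intermediate
9 | 4-[3-(tert-butyldimethylsilyloxy)prop-1-yn-1-yl]-2,6-dimethoxyphenyl 4-methylbenzenesulfonate | CC(C)(C)[Si](C)(C)OCC#Cc1cc(OC)c(OS(=O)(=O)c2ccc(C)cc2)c(OC)c1 | intermediate
10 | 4-[(1Z)-3-(tert-butyldimethylsilyloxy)prop-1-en-1-yl]-2,6-dimethoxyphenyl 4-methylbenzenesulfonate | CC(C)(C)[Si](C)(C)OC/C=C\c1cc(OC)c(OS(=O)(=O)c2ccc(C)cc2)c(OC)c1 | intermediate
11 | 4-[(2R,3S)-3-(tert-butyldimethylsilyloxymethyl)oxiran-2-yl]-2,6-dimethoxyphenyl 4-methylbenzenesulfonate | CC(C)(C)[Si](C)(C)OC[C@@H]1O[C@@H]1c1cc(OC)c(OS(=O)(=O)c2ccc(C)cc2)c(OC)c1 | intermediate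
12 | methyl 3-[(2S,3R)-3-(tert-butyldimethylsilyloxymethyl)-2-[3,5-dimethoxy-4-(4-methylbenzenesulfonyloxy)phenyl]-7-methoxy-2,3-dihydro-1-benzofuran-5-yl]propanoate | COC(=O)CCc1cc(OC)c2c(c1)[C@H](CO[Si](C)(C)C(C)(C)C)[C@@H](c1cc(OC)c(OS(=O)(=O)c3ccc(C)cc3)c(OC)c1)O2 | intermediate
13 | methyl 3-[(2S,3R)-2-[3,5-dimethoxy-4-(4-methylbenzenesulfonyloxy)phenyl]-3-(hydroxymethyl)-7-methoxy-2,3-dihydro-1-benzofuran-5-yl]propanoate | COC(=O)CCc1cc(OC)c2c(c1)[C@H](CO)[C@@H](c1cc(OC)c(OS(=O)(=O)c3ccc(C)cc3)c(OC)c1)O2 | intermediate
14 | methyl 3-[(2S,3R)-2-(4-hydroxy-3,5-dimethoxyphenyl)-3-(hydroxymethyl)-7-methoxy-2,3-dihydro-1-benzofuran-5-yl]propanoate | COC(=O)CCc1cc(OC)c2c(c1)[C@H](CO)[C@@H](c1cc(OC)c(O)c(OC)c1)O2 | target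

Total step count: 11. Longest linear sequence: 7 steps (steps 4, 6, 7, 8, 9, 10, 11, from 5 to 14).

**Steps least certain to work**

Step 9 (key step). Most likely to fail on regiochemistry: the palladacycle may open the epoxide at the benzylic carbon C2 instead of C3, because a benzylic carbon stays activated towards a soft metal nucleophile even on an electron-poor ring, while C3 is deactivated by the neighbouring C9 oxygen. Three further processes threaten it: the palladacycle may engage a secondary carbon too slowly and be consumed by a second molecule of the iodide or by collapse onto norbornene; palladium or adventitious Lewis acid may isomerise the aryl epoxide to a carbonyl compound; and iodide may pre-open the epoxide, replacing the single inversion by a double inversion and eroding the trans relationship.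

The fallback uses known chemistry and forms C2–C3 by rhodium carbenoid C–H insertion. It sets out from bromide 6 and comes back at alcohol 13.
- Stille coupling of 6 with (tributylstannyl)methanol [Pd(PPh3)4, dioxane, 90 °C] gives 4-(hydroxymethyl)-2,6-dimethoxyphenyl 4-methylbenzenesulfonate F1.
- Commercial methyl 3-(4-hydroxy-3-methoxyphenyl)propanoate is iodinated ortho to the hydroxyl group (N-iodosuccinimide, MeCN) to methyl 3-(4-hydroxy-3-iodo-5-methoxyphenyl)propanoate F2.
- Mitsunobu etherification of F2 with F1 (PPh3, DIAD, THF) gives methyl 3-[4-[[3,5-dimethoxy-4-(4-methylbenzenesulfonyloxy)phenyl]methoxy]-3-iodo-5-methoxyphenyl]propanoate F3.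
- Palladium-catalysed coupling of the aryl iodide with tert-butyl diazoacetate [Pd(PPh3)4, Ag2CO3, Et3N, toluene, rt] gives tert-butyl 2-diazo-2-[2-[[3,5-dimethoxy-4-(4-methylbenzenesulfonyloxy)phenyl]methoxy]-3-methoxy-5-(3-methoxy-3-oxopropyl)phenyl]acetate F4.
- Rh2(S-PTTL)4 or its enantiomer, whichever gives the 2S configuration, in toluene at low temperature should insert the carbenoid into the ArO–CH2–aryl C–H bond to give tert-butyl (2S,3R)-cis-2-[3,5-dimethoxy-4-(4-methylbenzenesulfonyloxy)phenyl]-7-methoxy-5-(3-methoxy-3-oxopropyl)-2,3-dihydro-1-benzofuran-3-carboxylate F5.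
- DBU in toluene epimerises C3 to the (2S,3S)-trans tert-butyl ester F6.
- CF3CO2H in CH2Cl2 cleaves the tert-butyl ester to (2S,3S)-trans-2-[3,5-dimethoxy-4-(4-methylbenzenesulfonyloxy)phenyl]-7-methoxy-5-(3-methoxy-3-oxopropyl)-2,3-dihydro-1-benzofuran-3-carboxylic acid F7.
- BH3·THF reduces the acid in the presence of the methyl ester to 13.

Step 8. Most likely to go wrong: loss of the cis geometry through rotation in the radical intermediate of the manganese oxo transfer, or insufficient facial selectivity caused by the polar allylic substituent. The fallback uses a hydroxyl-directed, concerted oxygen transfer, sets out from 10 and comes back at 11. Desilylation (HF·pyridine, THF) gives 4-[(1Z)-3-hydroxyprop-1-en-1-yl]-2,6-dimethoxyphenyl 4-methylbenzenesulfonate F8. Sharpless asymmetric epoxidation [Ti(OiPr)4, L-(+)-diisopropyl tartrate, t-BuOOH, 4 Å molecular sieves, CH2Cl2, −20 °C] should give 4-[(2R,3S)-3-(hydroxymethyl)oxiran-2-yl]-2,6-dimethoxyphenyl 4-methylbenzenesulfonate F9 with full retention of the cis geometry. Silylation (TBSCl, imidazole, CH2Cl2) returns 11.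

Step 11. Most likely to go wrong: incomplete S–O cleavage at the hindered sulfonate, or opening of the para-hydroxybenzyl ether once the phenoxide is formed in basic methanol. The fallback removes the sulfonate hydrolytically, sets out from 13 and comes back at 14. KOH in aqueous MeOH at reflux cleaves the sulfonate and saponifies the ester to 3-[(2S,3R)-2-(4-hydroxy-3,5-dimethoxyphenyl)-3-(hydroxymethyl)-7-methoxy-2,3-dihydro-1-benzofuran-5-yl]propanoic acid F10. Selective methylation of the carboxylic acid (Me3SiCHN2, MeOH/toluene, 0 °C) gives 14.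

Step 3. Most likely to go wrong: incomplete halogen exchange, because the equilibrium is driven only by salt solubility and the ortho methoxy group slows the copper step, leaving bromide and iodide that are hard to separate. The fallback replaces exchange by borylation and iodination, sets out from 3 and comes back at 4. Miyaura borylation [PdCl2(dppf), B2pin2, KOAc, dioxane, 90 °C] gives methyl 3-[3-methoxy-4-(4,4,5,5-tetramethyl-1,3,2-dioxaborolan-2-yl)phenyl]propanoate F11. Copper-catalysed iododeboronation (CuI, 1,10-phenanthroline, KI, MeOH/H2O, air, 80 °C) gives 4.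

**Further compounds**

F1 | step 9 | 4-(hydroxymethyl)-2,6-dimethoxyphenyl 4-methylbenzenesulfonate | COc1cc(CO)cc(OC)c1OS(=O)(=O)c1ccc(C)cc1
F2 | step 9 | methyl 3-(4-hydroxy-3-iodo-5-methoxyphenyl)propanoate | COC(=O)CCc1cc(I)c(O)c(OC)c1
F3 | step 9 | methyl 3-[4-[[3,5-dimethoxy-4-(4-methylbenzenesulfonyloxy)phenyl]methoxy]-3-iodo-5-methoxyphenyl]propanoate | COC(=O)CCc1cc(I)c(OCc2cc(OC)c(OS(=O)(=O)c3ccc(C)cc3)c(OC)c2)c(OC)c1
F4 | step 9 | tert-butyl 2-diazo-2-[2-[[3,5-dimethoxy-4-(4-methylbenzenesulfonyloxy)phenyl]methoxy]-3-methoxy-5-(3-methoxy-3-oxopropyl)phenyl]acetate | COC(=O)CCc1cc(OC)c(OCc2cc(OC)c(OS(=O)(=O)c3ccc(C)cc3)c(OC)c2)c(c1)C(=[N+]=[N-])C(=O)OC(C)(C)C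
F5 | step 9 | tert-butyl (2S,3R)-cis-2-[3,5-dimethoxy-4-(4-methylbenzenesulfonyloxy)phenyl]-7-methoxy-5-(3-methoxy-3-oxopropyl)-2,3-dihydro-1-benzofuran-3-carboxylate | COC(=O)CCc1cc(OC)c2c(c1)[C@@H](C(=O)OC(C)(C)C)[C@@H](c1cc(OC)c(OS(=O)(=O)c3ccc(C)cc3)c(OC)c1)O2
F6 | step 9 | tert-butyl (2S,3S)-trans-2-[3,5-dimethoxy-4-(4-methylbenzenesulfonyloxy)phenyl]-7-methoxy-5-(3-methoxy-3-oxopropyl)-2,3-dihydro-1-benzofuran-3-carboxylate | COC(=O)CCc1cc(OC)c2c(c1)[C@H](C(=O)OC(C)(C)C)[C@@H](c1cc(OC)c(OS(=O)(=O)c3ccc(C)cc3)c(OC)c1)O2
F7 | step 9 | (2S,3S)-trans-2-[3,5-dimethoxy-4-(4-methylbenzenesulfonyloxy)phenyl]-7-methoxy-5-(3-methoxy-3-oxopropyl)-2,3-dihydro-1-benzofuran-3-carboxylic acid | COC(=O)CCc1cc(OC)c2c(c1)[C@H](C(=O)O)[C@@H](c1cc(OC)c(OS(=O)(=O)c3ccc(C)cc3)c(OC)c1)O2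
F8 | step 8 | 4-[(1Z)-3-hydroxyprop-1-en-1-yl]-2,6-dimethoxyphenyl 4-methylbenzenesulfonate | OC/C=C\c1cc(OC)c(OS(=O)(=O)c2ccc(C)cc2)c(OC)c1
F9 | step 8 | 4-[(2R,3S)-3-(hydroxymethyl)oxiran-2-yl]-2,6-dimethoxyphenyl 4-methylbenzenesulfonate | OC[C@@H]1O[C@@H]1c1cc(OC)c(OS(=O)(=O)c2ccc(C)cc2)c(OC)c1
F10 | step 11 | 3-[(2S,3R)-2-(4-hydroxy-3,5-dimethoxyphenyl)-3-(hydroxymethyl)-7-methoxy-2,3-dihydro-1-benzofuran-5-yl]propanoic acid | OC(=O)CCc1cc(OC)c2c(c1)[C@H](CO)[C@@H](c1cc(OC)c(O)c(OC)c1)O2
F11 | step 3 | methyl 3-[3-methoxy-4-(4,4,5,5-tetramethyl-1,3,2-dioxaborolan-2-yl)phenyl]propanoate | COC(=O)CCc1ccc(B2OC(C)(C)C(C)(C)O2)c(OC)c1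
A1 | alternative 1 | methyl 3-[4-[[(1S)-1-(4-benzyloxy-3,5-dimethoxyphenyl)prop-2-en-1-yl]oxy]-3-iodo-5-methoxyphenyl]propanoate | C=C[C@@H](c1cc(OC)c(OCc2ccccc2)c(OC)c1)Oc1c(I)cc(CCC(=O)OC)cc1OC
A2 | alternative 1 | methyl 3-[(2S,3R)-2-(4-benzyloxy-3,5-dimethoxyphenyl)-7-methoxy-3-[(2,2,6,6-tetramethylpiperidin-1-yl)oxymethyl]-2,3-dihydro-1-benzofuran-5-yl]propanoate | COC(=O)CCc1cc(OC)c2c(c1)[C@H](CON1C(C)(C)CCCC1(C)C)[C@@H](c1cc(OC)c(OCc3ccccc3)c(OC)c1)O2
A3 | alternative 2 | methyl 2-[2-[(4-benzyloxy-3,5-dimethoxyphenyl)methoxy]-5-bromo-3-methoxyphenyl]-2-diazoacetate | COC(=O)C(=[N+]=[N-])c1cc(Br)cc(OC)c1OCc1cc(OC)c(OCc2ccccc2)c(OC)c1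
A4 | alternative 2 | methyl (2S,3S)-trans-2-(4-benzyloxy-3,5-dimethoxyphenyl)-5-bromo-7-methoxy-2,3-dihydro-1-benzofuran-3-carboxylate | Brc1cc(OC)c2c(c1)[C@H](C(=O)OC)[C@@H](c1cc(OC)c(OCc3ccccc3)c(OC)c1)O2
A5 | alternative 3 | methyl 3-[3-[1-(benzenesulfonyl)-2-(tert-butyldimethylsilyloxy)ethyl]-4-hydroxy-5-methoxyphenyl]propanoate (racemic) | COC(=O)CCc1cc(OC)c(O)c(c1)C(CO[Si](C)(C)C(C)(C)C)S(=O)(=O)c1ccccc1
A6 | alternative 3 | trans-1-[(4-benzyloxy-3,5-dimethoxyphenyl)methyl]-2,5-dimethylthiolan-1-ium tetrafluoroborate (one enantiomer, configuration not encoded in the SMILES) | CC1CCC(C)[S+]1Cc1cc(OC)c(OCc2ccccc2)c(OC)c1.F[B-](F)(F)F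
A7 | alternative 3 | methyl 3-[5-[2-(tert-butyldimethylsilyloxy)ethylidene]-3-methoxy-4-oxocyclohexa-1,5-dien-1-yl]propanoate (ortho-quinone methide) | COC(=O)CCC1=CC(=CCO[Si](C)(C)C(C)(C)C)C(=O)C(OC)=C1
A8 | alternative 3 | methyl 3-[(2S,3R)-2-(4-benzyloxy-3,5-dimethoxyphenyl)-3-(tert-butyldimethylsilyloxymethyl)-7-methoxy-2,3-dihydro-1-benzofuran-5-yl]propanoate | COC(=O)CCc1cc(OC)c2c(c1)[C@H](CO[Si](C)(C)C(C)(C)C)[C@@H](c1cc(OC)c(OCc3ccccc3)c(OC)c1)O2
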